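**Plan**

- Retrosynthesis: the C10 acetate is traced to a C10 ketone. Removing C9 (cutting C8–C9 and C9–C10, re-joining C8–C10) turns the cycloheptenone into the silyl enol ether of a trans-hydrindan-10-one.
- The six-membered ring is then cut at C7–C8 (enolate alkylation), the isopropyl group at C4 (organocerium addition), the side chain at C5–C6 (aldol) and the C1–C10 bond (conjugate addition), back to 3-methylcyclopent-2-en-1-one.
- Forward: the cyclopentane is the starting ring; C1, C5/C6 and C4 are set on it; the six-membered ring closes at C7–C8 and is enlarged by C9 to the seven-membered ring; the two esters go on last.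
- Enabling feature: in the ring C1–C5–C6–C7–C8–C9–C10 the oxygenated C10 lies between the quaternary C1 and the C9=C8(CH3) olefin. This is the pattern left when CH2 is inserted between the carbonyl carbon and the methylated α-carbon of a cyclohexanone whose other α-carbon (C1) cannot enolise.
- Stereochemistry: C1 from a ligand-controlled copper-catalysed conjugate addition; C5 and C6 from an anti aldol addition on the methyl face; C4 from addition trans to the C5 side chain; C10 from axial hydride delivery followed by Mitsunobu inversion.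

Key step: step 10

Convention: locants follow the daucane skeleton throughout (C1 angular quaternary carbon with CH3, C2 and C3 ring CH2, C4 isopropyl carbinol, C5 ring-fusion CH, C6 anisoate carbon, C7 CH2, C8 methyl-bearing olefinic carbon, C9 olefinic CH, C10 acetate carbon). β is the face of the C1 methyl group, α the opposite face.

Assumption: the antipode of the phosphinamine ligand in step 1 is the one whose sense of induction gives (S)-C1; every later stereocentre is relayed from this centre.

**Route**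

Step 1
Reactants: 1 3-methylcyclopent-2-en-1-one; 2 2-bromobut-1-ene
Product: 6 {[(3S)-3-(but-1-en-2-yl)-3-methylcyclopent-1-en-1-yl]oxy}trimethylsilane, via but-1-en-2-yllithium 3 (not isolated), via (but-1-en-2-yl)dimethylalane 4 (not isolated), via dimethylaluminium enolate 5 (not isolated)
Conditions: 2, t-BuLi (2 equiv), Et2O, −78 °C; Me2AlCl, −78 → −30 °C; 1, copper thiophene-2-carboxylate Cu(O2CC4H3S) (10 mol%), Ph2PN[CH(CH3)(2-naphthyl)]2 (SimplePhos-type ligand, 11 mol%), Et2O, −30 → −10 °C; Me3SiOTf, −78 → 0 °C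
Reagents that add atoms: trimethylsilyl trifluoromethanesulfonate, C[Si](C)(C)OS(=O)(=O)C(F)(F)F
Why: Bromine–lithium exchange and transmetallation give alkenylalane 4, whose alkenyl group the chiral copper–phosphinamine catalyst transfers to the β-carbon of the enone (copper-catalysed asymmetric conjugate addition of an alkenylalane to a β-methyl cyclic enone), the ligand antipode being chosen so that the new quaternary C1 is (S), and O-silylation of the regiodefined aluminium enolate 5 stores the C4=C5 enolate as 6.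

Step 2
Reactants: 6 {[(3S)-3-(but-1-en-2-yl)-3-methylcyclopent-1-en-1-yl]oxy}trimethylsilane; 7 (benzyloxy)acetaldehyde
Product: 9 (2S,3S)-2-[(1R)-2-(benzyloxy)-1-hydroxyethyl]-3-(but-1-en-2-yl)-3-methylcyclopentan-1-one, via lithium enolate 8 (not isolated)
Conditions: MeLi, THF, 0 °C; 7, −78 °C; sat. aq. NH4Cl at −78 °C
Reagents that add atoms: none
Why: MeLi cleaves the O–Si bond to release lithium enolate 8 without regiochemical scrambling, and its aldol addition through a chair Zimmerman–Traxler transition state, in which the ring fixes the (E)-enolate geometry, should give the anti adduct (C5/C6) with the aldehyde approaching C5 on the face of the C1 methyl, away from the bulkier α-branched but-1-en-2-yl group, so that the side chain ends cis to the methyl group.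

Step 3
Reactants: 9 (2S,3S)-2-[(1R)-2-(benzyloxy)-1-hydroxyethyl]-3-(but-1-en-2-yl)-3-methylcyclopentan-1-one; 10 isopropyllithium
Product: 12 (1R,2S,3S)-2-[(1R)-2-(benzyloxy)-1-hydroxyethyl]-3-(but-1-en-2-yl)-3-methyl-1-(propan-2-yl)cyclopentan-1-ol, via isopropylcerium dichloride 11 (not isolated)
Conditions: i-PrLi (3.3 equiv), CeCl3 (3.5 equiv), THF, −78 °C; 9, −78 → −40 °C; aq. NH4Cl
Reagents that add atoms: none
Why: The organocerium reagent is nucleophilic but weakly basic, so after deprotonating the C6 hydroxyl it adds to the hindered, enolisable ketone without retro-aldol cleavage (organocerium 1,2-addition), and it attacks C4 on the α face, trans to the C5 side chain, which places the isopropyl group α and the tertiary hydroxyl β, cis to the C1 methyl.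

Step 4
Reactants: 12 (1R,2S,3S)-2-[(1R)-2-(benzyloxy)-1-hydroxyethyl]-3-(but-1-en-2-yl)-3-methyl-1-(propan-2-yl)cyclopentan-1-ol
Product: 13 triethyl{[(1R,2S,3S)-2-[(1R)-2-(benzyloxy)-1-(triethylsilyloxy)ethyl]-3-(but-1-en-2-yl)-3-methyl-1-(propan-2-yl)cyclopentyl]oxy}silane
Conditions: Et3SiOTf (3 equiv), 2,6-lutidine, CH2Cl2, −78 → 0 °C
Reagents that add atoms: triethylsilyl trifluoromethanesulfonate, CC[Si](CC)(CC)OS(=O)(=O)C(F)(F)F
Why: A silyl triflate with a hindered pyridine base silylates both the secondary C6 hydroxyl and the hindered tertiary C4 hydroxyl (silyl ether formation), which removes the acidic protons and the alkoxide nucleophiles before the base-mediated steps and touches no stereocentre.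

Step 5
Reactants: 13 triethyl{[(1R,2S,3S)-2-[(1R)-2-(benzyloxy)-1-(triethylsilyloxy)ethyl]-3-(but-1-en-2-yl)-3-methyl-1-(propan-2-yl)cyclopentyl]oxy}silane
Product: 15 1-[(1S,2S,3R)-2-[(1R)-2-(benzyloxy)-1-(triethylsilyloxy)ethyl]-1-methyl-3-(propan-2-yl)-3-(triethylsilyloxy)cyclopentyl]propan-1-one, via ozonide 14 (not isolated)
Conditions: O3, CH2Cl2, −78 °C (indicator end point); PPh3, −78 °C → rt
Reagents that add atoms: ozone, [O-][O+]=O
Why: Ozone cleaves the only C=C bond, the 1,1-disubstituted alkene, through ozonide 14, which PPh3 reduces to the C10 ethyl ketone with loss of formaldehyde (ozonolysis with reductive work-up), while the benzyl and silyl ethers should survive a controlled ozone dose at −78 °C.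

Step 6
Reactants: 15 1-[(1S,2S,3R)-2-[(1R)-2-(benzyloxy)-1-(triethylsilyloxy)ethyl]-1-methyl-3-(propan-2-yl)-3-(triethylsilyloxy)cyclopentyl]propan-1-one
Product: 16 1-[(1S,2S,3R)-2-[(1R)-2-hydroxy-1-(triethylsilyloxy)ethyl]-1-methyl-3-(propan-2-yl)-3-(triethylsilyloxy)cyclopentyl]propan-1-one
Conditions: H2 (1 atm), Pd/C, EtOAc, rt
Reagents that add atoms: none
Why: Hydrogenolysis of the benzyl ether over Pd/C in a neutral aprotic solvent frees the C7 hydroxyl and leaves the hindered ketone and the silyl ethers in place.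

Step 7
Reactants: 16 1-[(1S,2S,3R)-2-[(1R)-2-hydroxy-1-(triethylsilyloxy)ethyl]-1-methyl-3-(propan-2-yl)-3-(triethylsilyloxy)cyclopentyl]propan-1-one
Product: 17 1-[(1S,2S,3R)-2-[(1R)-2-iodo-1-(triethylsilyloxy)ethyl]-1-methyl-3-(propan-2-yl)-3-(triethylsilyloxy)cyclopentyl]propan-1-one
Conditions: PPh3, I2, imidazole, CH2Cl2, 0 °C → rt
Reagents that add atoms: iodine, II
Why: Appel-type iodination converts the primary alcohol into the iodide by SN2 displacement of its alkoxyphosphonium ion under imidazole-buffered conditions that the silyl ethers tolerate.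

Step 8
Reactants: 17 1-[(1S,2S,3R)-2-[(1R)-2-iodo-1-(triethylsilyloxy)ethyl]-1-methyl-3-(propan-2-yl)-3-(triethylsilyloxy)cyclopentyl]propan-1-one
Product: 19 (1R,3aS,7S,7aS)-3a,5-dimethyl-1-(propan-2-yl)-1,7-bis(triethylsilyloxy)octahydro-4H-inden-4-one (both C8 epimers), via potassium enolate 18 (not isolated)
Conditions: KN(SiMe3)2 (1.2 equiv), THF, −78 °C → rt
Reagents that add atoms: none
Why: The base can deprotonate the C10 ketone only at C8 because C1 is quaternary, and the enolate closes the six-membered ring by C-alkylation at C7 in the 6-(enolendo)-exo-tet mode allowed by Baldwin's rules for enolates (intramolecular ketone alkylation), the trans ring fusion following from the C1/C5 configuration already in place and the new C8 centre being of no consequence because it becomes sp2 in the next step.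

Step 9
Reactants: 19 (1R,3aS,7S,7aS)-3a,5-dimethyl-1-(propan-2-yl)-1,7-bis(triethylsilyloxy)octahydro-4H-inden-4-one
Product: 21 (1R,3aS,7S,7aS)-3a,5-dimethyl-1-(propan-2-yl)-1,7-bis(triethylsilyloxy)-4-(trimethylsilyloxy)-2,3,3a,6,7,7a-hexahydro-1H-indene, via potassium enolate 20 (not isolated)
Conditions: KN(SiMe3)2 (1.5 equiv), THF, −78 → 0 °C; Me3SiCl, Et3N, −78 °C → rt
Reagents that add atoms: chlorotrimethylsilane, C[Si](C)(C)Cl
Why: C8 is the only enolisable position, so deprotonation and O-silylation of enolate 20 (enolate trapping) should give the tetrasubstituted C8=C10 silyl enol ether as a single regioisomer, which also erases the C8 stereocentre.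

Step 10
Reactants: 21 (1R,3aS,7S,7aS)-3a,5-dimethyl-1-(propan-2-yl)-1,7-bis(triethylsilyloxy)-4-(trimethylsilyloxy)-2,3,3a,6,7,7a-hexahydro-1H-indene; 22 diiodomethane
Product: 26 (1R,3aS,8S,8aS)-3a,6-dimethyl-1-(propan-2-yl)-1,8-bis(triethylsilyloxy)-2,3,3a,7,8,8a-hexahydroazulen-4(1H)-one, via ethyl(iodomethyl)zinc 23 (not isolated), via siloxycyclopropane 24 (not isolated), via chloro ketone 25 (not isolated)
Conditions: Et2Zn, CH2I2 (3 equiv each), CH2Cl2, 0 °C → rt; cold aq. NaHCO3 work-up, crude; FeCl3 (2.5 equiv), pyridine (1 equiv), DMF, 0 °C → rt; NaOAc, MeOH, 60 °C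
Reagents that add atoms: none
Why: Zinc carbenoid 23 transfers its methylene (C9) to the electron-rich tetrasubstituted enol ether in a concerted, stereospecific syn [2+1] addition that forms the C8–C9 and C9–C10 bonds and closes the three-membered ring of 24 (Simmons–Smith reaction, Furukawa variant). FeCl3 then oxidises the siloxycyclopropane by one electron with loss of the silyl group as Me3SiCl, and the oxygen-centred radical undergoes β-scission of the shared C8–C10 bond, so the seven-membered ring arises by ring expansion (homolytic cleavage of the zero bridge) and not by a new cyclisation; the tertiary C8 radical takes chlorine from a second FeCl3 to give 25. NaOAc removes HCl by an E1cB pathway through the C9 enolate, which places the double bond in conjugation as C8=C9. The closest known reaction type is the Saegusa-type FeCl3 ring expansion of 1-siloxybicyclo[n.1.0]alkanes to cycloalk-2-enones, the parent case being 2-methylcyclohexanone to 3-methylcyclohept-2-enone. No lasting stereocentre is created, because the two cyclopropane carbons end as a carbonyl carbon and an sp2 carbon, so the face of methylene transfer is immaterial and C1, C4, C5 and C6 are untouched. The selectivity needed is regiochemical and the substrate secures it: the quaternary C1 allows only the C8=C10 enol ether, and cleavage of the internal bond is preferred over the external C9–C10 bond because it releases the tertiary C8 radical and more ring strain.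

Step 11
Reactants: 26 (1R,3aS,8S,8aS)-3a,6-dimethyl-1-(propan-2-yl)-1,8-bis(triethylsilyloxy)-2,3,3a,7,8,8a-hexahydroazulen-4(1H)-one
Product: 27 (1R,3aS,8S,8aS)-1,8-dihydroxy-3a,6-dimethyl-1-(propan-2-yl)-2,3,3a,7,8,8a-hexahydroazulen-4(1H)-one
Conditions: HF (48% aq.), MeCN, 0 °C → rt
Reagents that add atoms: none
Why: Fluoride-assisted Si–O cleavage removes both triethylsilyl ethers without affecting the enone or any stereocentre, and any silyl group already lost under FeCl3 converges on the same diol (silyl ether deprotection).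

Step 12
Reactants: 27 (1R,3aS,8S,8aS)-1,8-dihydroxy-3a,6-dimethyl-1-(propan-2-yl)-2,3,3a,7,8,8a-hexahydroazulen-4(1H)-one; 28 4-methoxybenzoyl chloride
Product: 29 (3R,3aS,4S,8aS)-3-hydroxy-6,8a-dimethyl-8-oxo-3-(propan-2-yl)-1,2,3,3a,4,5,8,8a-octahydroazulen-4-yl 4-methoxybenzoate
Conditions: pyridine, DMAP (cat.), CH2Cl2, 0 °C → rt
Reagents that add atoms: none
Why: DMAP-catalysed acylation with the acid chloride esterifies the secondary C6 hydroxyl, whereas the tertiary C4 hydroxyl next to the isopropyl group is too hindered to react, so the anisoate should be installed regioselectively (nucleophile-catalysed esterification).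

Step 13
Reactants: 29 (3R,3aS,4S,8aS)-3-hydroxy-6,8a-dimethyl-8-oxo-3-(propan-2-yl)-1,2,3,3a,4,5,8,8a-octahydroazulen-4-yl 4-methoxybenzoate
Product: 30 (3R,3aS,4S,8S,8aS)-3,8-dihydroxy-6,8a-dimethyl-3-(propan-2-yl)-1,2,3,3a,4,5,8,8a-octahydroazulen-4-yl 4-methoxybenzoate
Conditions: NaBH4, CeCl3·7H2O, MeOH, −40 → 0 °C
Reagents that add atoms: none
Why: Luche reduction gives clean 1,2-reduction of the enone, and the hydride should enter C10 axially on the α face, anti to the pseudo-axial C1 methyl that screens the β face, which gives the pseudo-equatorial 10β-alcohol (10S), the epimer required for the inversion in the last step.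

Step 14
Reactants: 30 (3R,3aS,4S,8S,8aS)-3,8-dihydroxy-6,8a-dimethyl-3-(propan-2-yl)-1,2,3,3a,4,5,8,8a-octahydroazulen-4-yl 4-methoxybenzoate; 31 acetic acid
Product: 32 (3R,3aS,4S,8R,8aS)-8-(acetyloxy)-3-hydroxy-6,8a-dimethyl-3-(propan-2-yl)-1,2,3,3a,4,5,8,8a-octahydroazulen-4-yl 4-methoxybenzoate
Conditions: PPh3, DIAD, toluene, 0 °C → rt
Reagents that add atoms: none
Why: Mitsunobu esterification activates the allylic 10β-hydroxyl as an alkoxyphosphonium ion that acetate displaces by SN2 from the α face (the trajectory the hydride used), which installs the acetate with inversion to the 10α (10R) configuration of the target, while the tertiary C4 hydroxyl does not react under these conditions.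

**Compound list**

1 | 3-methylcyclopent-2-en-1-one | CC1=CC(=O)CC1 | starting material
2 | 2-bromobut-1-ene | C=C(Br)CC | starting material
3 | but-1-en-2-yllithium | [Li]C(=C)CC | intermediate
4 | (but-1-en-2-yl)dimethylalane | C[Al](C)C(=C)CC | intermediate
5 | dimethylaluminium (3S)-3-(but-1-en-2-yl)-3-methylcyclopent-1-en-1-olate | C[Al](C)OC1=C[C@@](C)(C(=C)CC)CC1 | intermediate
6 | {[(3S)-3-(but-1-en-2-yl)-3-methylcyclopent-1-en-1-yl]oxy}trimethylsilane | C[Si](C)(C)OC1=C[C@@](C)(C(=C)CC)CC1 | intermediate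
7 | (benzyloxy)acetaldehyde | O=CCOCc1ccccc1 | starting material
8 | lithium (3S)-3-(but-1-en-2-yl)-3-methylcyclopent-1-en-1-olate | [Li]OC1=C[C@@](C)(C(=C)CC)CC1 | intermediate
9 | (2S,3S)-2-[(1R)-2-(benzyloxy)-1-hydroxyethyl]-3-(but-1-en-2-yl)-3-methylcyclopentan-1-one (anti aldol; side chain cis to the C1 methyl) | c1ccccc1COC[C@H](O)[C@H]1C(=O)CC[C@]1(C)C(=C)CC | intermediate
10 | isopropyllithium (propan-2-yllithium) | [Li]C(C)C | starting material
11 | isopropylcerium dichloride | CC(C)[Ce](Cl)Cl | intermediate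
12 | (1R,2S,3S)-2-[(1R)-2-(benzyloxy)-1-hydroxyethyl]-3-(but-1-en-2-yl)-3-methyl-1-(propan-2-yl)cyclopentan-1-ol (4β-OH, 4α-isopropyl) | c1ccccc1COC[C@H](O)[C@H]1[C@](O)(C(C)C)CC[C@]1(C)C(=C)CC | intermediate
13 | triethyl{[(1R,2S,3S)-2-[(1R)-2-(benzyloxy)-1-(triethylsilyloxy)ethyl]-3-(but-1-en-2-yl)-3-methyl-1-(propan-2-yl)cyclopentyl]oxy}silane | c1ccccc1COC[C@H](O[Si](CC)(CC)CC)[C@H]1[C@](O[Si](CC)(CC)CC)(C(C)C)CC[C@]1(C)C(=C)CC | intermediate
14 | ozonide of 13 (3-ethyl-1,2,4-trioxolan-3-yl group on C1 in place of the but-1-en-2-yl group; both epimers at the trioxolane carbon) | c1ccccc1COC[C@H](O[Si](CC)(CC)CC)[C@H]1[C@](O[Si](CC)(CC)CC)(C(C)C)CC[C@]1(C)C2(CC)OOCO2 | intermediate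
15 | 1-[(1S,2S,3R)-2-[(1R)-2-(benzyloxy)-1-(triethylsilyloxy)ethyl]-1-methyl-3-(propan-2-yl)-3-(triethylsilyloxy)cyclopentyl]propan-1-one | c1ccccc1COC[C@H](O[Si](CC)(CC)CC)[C@H]1[C@](O[Si](CC)(CC)CC)(C(C)C)CC[C@]1(C)C(=O)CC | intermediate
16 | 1-[(1S,2S,3R)-2-[(1R)-2-hydroxy-1-(triethylsilyloxy)ethyl]-1-methyl-3-(propan-2-yl)-3-(triethylsilyloxy)cyclopentyl]propan-1-one | OC[C@H](O[Si](CC)(CC)CC)[C@H]1[C@](O[Si](CC)(CC)CC)(C(C)C)CC[C@]1(C)C(=O)CC | intermediate
17 | 1-[(1S,2S,3R)-2-[(1R)-2-iodo-1-(triethylsilyloxy)ethyl]-1-methyl-3-(propan-2-yl)-3-(triethylsilyloxy)cyclopentyl]propan-1-one | IC[C@H](O[Si](CC)(CC)CC)[C@H]1[C@](O[Si](CC)(CC)CC)(C(C)C)CC[C@]1(C)C(=O)CC | intermediate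
18 | potassium enolate of 17 (C8=C10 enolate of the ethyl ketone) | IC[C@H](O[Si](CC)(CC)CC)[C@H]1[C@](O[Si](CC)(CC)CC)(C(C)C)CC[C@]1(C)C(O[K])=CC | intermediate
19 | (1R,3aS,7S,7aS)-3a,5-dimethyl-1-(propan-2-yl)-1,7-bis(triethylsilyloxy)octahydro-4H-inden-4-one (trans-fused; both C8 epimers) | CC[Si](CC)(CC)O[C@H]1CC(C)C(=O)[C@@]2(C)CC[C@@](O[Si](CC)(CC)CC)(C(C)C)[C@H]12 | intermediate
20 | potassium enolate of 19 (C8=C10) | CC[Si](CC)(CC)O[C@H]1CC(C)=C(O[K])[C@@]2(C)CC[C@@](O[Si](CC)(CC)CC)(C(C)C)[C@H]12 | intermediate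
21 | (1R,3aS,7S,7aS)-3a,5-dimethyl-1-(propan-2-yl)-1,7-bis(triethylsilyloxy)-4-(trimethylsilyloxy)-2,3,3a,6,7,7a-hexahydro-1H-indene | CC[Si](CC)(CC)O[C@H]1CC(C)=C(O[Si](C)(C)C)[C@@]2(C)CC[C@@](O[Si](CC)(CC)CC)(C(C)C)[C@H]12 | intermediate
22 | diiodomethane | ICI | starting material
23 | ethyl(iodomethyl)zinc | CC[Zn]CI | intermediate
24 | siloxycyclopropane from 21 (CH2 = C9 bridging C8 and C10; 1-trimethylsilyloxy-6-methylbicyclo[4.1.0]heptane unit, either face) | CC[Si](CC)(CC)O[C@H]1CC2(C)CC2(O[Si](C)(C)C)[C@@]3(C)CC[C@@](O[Si](CC)(CC)CC)(C(C)C)[C@H]13 | intermediate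
25 | (1R,3aS,8S,8aS)-6-chloro-3a,6-dimethyl-1-(propan-2-yl)-1,8-bis(triethylsilyloxy)octahydroazulen-4(1H)-one (both C8 epimers) | CC[Si](CC)(CC)O[C@H]1CC(C)(Cl)CC(=O)[C@@]2(C)CC[C@@](O[Si](CC)(CC)CC)(C(C)C)[C@H]12 | intermediate
26 | (1R,3aS,8S,8aS)-3a,6-dimethyl-1-(propan-2-yl)-1,8-bis(triethylsilyloxy)-2,3,3a,7,8,8a-hexahydroazulen-4(1H)-one | CC[Si](CC)(CC)O[C@H]1CC(C)=CC(=O)[C@@]2(C)CC[C@@](O[Si](CC)(CC)CC)(C(C)C)[C@H]12 | intermediate
27 | (1R,3aS,8S,8aS)-1,8-dihydroxy-3a,6-dimethyl-1-(propan-2-yl)-2,3,3a,7,8,8a-hexahydroazulen-4(1H)-one | O[C@H]1CC(C)=CC(=O)[C@@]2(C)CC[C@@](O)(C(C)C)[C@H]12 | intermediate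
28 | 4-methoxybenzoyl chloride | COc1ccc(cc1)C(Cl)=O | starting material
29 | (3R,3aS,4S,8aS)-3-hydroxy-6,8a-dimethyl-8-oxo-3-(propan-2-yl)-1,2,3,3a,4,5,8,8a-octahydroazulen-4-yl 4-methoxybenzoate | COc1ccc(C(=O)O[C@H]2CC(C)=CC(=O)[C@@]3(C)CC[C@@](O)(C(C)C)[C@H]23)cc1 | intermediate
30 | (3R,3aS,4S,8S,8aS)-3,8-dihydroxy-6,8a-dimethyl-3-(propan-2-yl)-1,2,3,3a,4,5,8,8a-octahydroazulen-4-yl 4-methoxybenzoate (10β-alcohol) | COc1ccc(C(=O)O[C@H]2CC(C)=C[C@H](O)[C@@]3(C)CC[C@@](O)(C(C)C)[C@H]23)cc1 | intermediate
31 | acetic acid | CC(=O)O | starting material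
32 | (3R,3aS,4S,8R,8aS)-8-(acetyloxy)-3-hydroxy-6,8a-dimethyl-3-(propan-2-yl)-1,2,3,3a,4,5,8,8a-octahydroazulen-4-yl 4-methoxybenzoate (CNP0256979.2) | COc1ccc(C(=O)O[C@H]2CC(C)=C[C@@H](OC(C)=O)[C@@]3(C)CC[C@@](O)(C(C)C)[C@H]23)cc1 | target

Total step count: 14. Longest linear sequence: 14 steps (1 to 32).

**Steps most likely to fail**

Step 1. The transfer of an α-branched alkenyl group to the β-carbon of a cyclopentenone may proceed with insufficient enantioselectivity or incomplete conversion, and the enolate regiochemistry may be partly lost on silylation. The fallback reverses the roles of the two C1 substituents; it sets out from 2 and returns at 6. Alkenyllithium 3, made from 2 as before, is added to 3-ethoxycyclopent-2-en-1-one and the adduct is hydrolysed with dilute acid (Stork–Danheiser sequence) to give 3-(but-1-en-2-yl)cyclopent-2-en-1-one F1. Copper-catalysed asymmetric 1,4-addition of MeMgBr (Cu(OTf)2 with a chiral N-heterocyclic carbene precursor of the antipode that delivers methyl to the face giving (S)-C1) then forms the C1–CH3 bond instead of the C1–C10 bond, and quenching of the magnesium enolate with Me3SiCl gives 6.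

Step 2. The aldol addition may show poor simple diastereoselection, delivering the aldehyde in the syn instead of the anti sense at C6. The fallback corrects C6 by inversion instead of relying on the transition-state preference; it sets out from 6 and returns at 12. The syn adduct (2S,3S)-2-[(1S)-2-(benzyloxy)-1-hydroxyethyl]-3-(but-1-en-2-yl)-3-methylcyclopentan-1-one F2 is taken through the organocerium addition of step 3 to the C6-epimeric diol (1R,2S,3S)-2-[(1S)-2-(benzyloxy)-1-hydroxyethyl]-3-(but-1-en-2-yl)-3-methyl-1-(propan-2-yl)cyclopentan-1-ol F3. Mitsunobu esterification of its secondary hydroxyl with 4-nitrobenzoic acid (PPh3, DIAD) inverts C6 and gives the 6-O-(4-nitrobenzoyl) ester of 12 F4. Methanolysis (K2CO3, MeOH) then gives 12.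

Step 14. Activation of the neopentylic allylic hydroxyl may be sluggish, and ionisation to the allyl cation would erode stereochemical fidelity and open the way to SN2′ substitution or elimination to a diene. The fallback sets C10 by reagent-controlled reduction instead of substitution; it sets out from 29 and returns at 32. Enone 29 is reduced under CBS conditions with the (S)-2-methyl-oxazaborolidine and catecholborane in toluene at low temperature, on the premise that the quaternary C1 side acts as the large group, so that hydride is delivered to the β face. This gives the 10α-alcohol (3R,3aS,4S,8R,8aS)-3,8-dihydroxy-6,8a-dimethyl-3-(propan-2-yl)-1,2,3,3a,4,5,8,8a-octahydroazulen-4-yl 4-methoxybenzoate F5. Acetylation (Ac2O, pyridine, DMAP) of the secondary allylic hydroxyl then gives 32 with no substitution at C10.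

**Further compounds**

F1 | step 1 | 3-(but-1-en-2-yl)cyclopent-2-en-1-one | C=C(CC)C1=CC(=O)CC1
F2 | step 2 | (2S,3S)-2-[(1S)-2-(benzyloxy)-1-hydroxyethyl]-3-(but-1-en-2-yl)-3-methylcyclopentan-1-one | c1ccccc1COC[C@@H](O)[C@H]1C(=O)CC[C@]1(C)C(=C)CC
F3 | step 2 | (1R,2S,3S)-2-[(1S)-2-(benzyloxy)-1-hydroxyethyl]-3-(but-1-en-2-yl)-3-methyl-1-(propan-2-yl)cyclopentan-1-ol | c1ccccc1COC[C@@H](O)[C@H]1[C@](O)(C(C)C)CC[C@]1(C)C(=C)CC
F4 | step 2 | 6-O-(4-nitrobenzoyl) ester of 12 | c1ccccc1COC[C@H](OC(=O)c2ccc(cc2)[N+](=O)[O-])[C@H]1[C@](O)(C(C)C)CC[C@]1(C)C(=C)CC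
F5 | step 14 | (3R,3aS,4S,8R,8aS)-3,8-dihydroxy-6,8a-dimethyl-3-(propan-2-yl)-1,2,3,3a,4,5,8,8a-octahydroazulen-4-yl 4-methoxybenzoate | COc1ccc(C(=O)O[C@H]2CC(C)=C[C@@H](O)[C@@]3(C)CC[C@@](O)(C(C)C)[C@H]23)cc1
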